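Do not read a flat line as a flask that needs more time or more heat; ask first what it stopped for.

| setting | Tuesday's | Saturday's | flask |
|---|---|---|---|
| L | 2 M | 2 M | 2.0 M |
| J | 0.60 equiv | 0.90 equiv | 0.600 equiv |
| temperature | 40 °C | 46 °C | 40 °C |
| remark | the very flask that is asked about, followed so far | run made earlier |  |
| time |  |  | 4.0 d |

- Tuesday's (time / h: Z / %, L / %): 8.00: 53.3, 43.6; 15.0: 52.0, 42.2; 25.0: 51.9, 44.6; 48.0: 53.9, 44.0; 96.0: 51.0, 42.9
- Saturday's (time / h: Z / %, L / %): 0.667: 68.7, 22.9; 2.00: 67.9, 22.5; 4.00: 69.9, 24.4; 6.00: 70.2, 23.6; 8.00: 68.6, 22.3

(readings scatter by 1 percentage point)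

- west: at 4.0 d raise the temperature by 25 K, then wait 50 h
- north: change nothing and wait 50 h more
- south-west: at 4.0 d add J, 50.0 % of the amount charged, then wait 50 h

- additions leave the volume as it is

* Z, in percent of the L first charged, at 4.0 d
* which option adds most Z ("none" when 2 percentage points or less is all one gets) (west / north / south-west / none)
* Z present, in percent of the L first charged, after west
* Z present, in percent of the L first charged, after north

1. Read Tuesday's flask directly: Z stands at 53.3 % after 8.00 h and at 51.0 % after 96.0 h, with no trend against a scatter of 1 percentage point, so take the mean of the readings, 52.4 %, as my value for Z.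

2. Reckon again without any Z reading. Each Z holds one J, so with J as limiting reagent the J ceiling is 60.0 %, the Z reached if each J charged lands on a fresh L.

3. Count that charge as used, with c(J) down to nothing, and let each complex missing from Z + L hold 2 J. Then Z is 2 × (L used) minus the ceiling, and the mean L of 43.5 % gives 53.1 %, which lies 0.70 points from the direct mean.

4. Try both ways on Saturday's run, whose ceiling is 90.0 %. Its mean L of 23.1 % gives 63.7 %, but its Z readings average 69.1 %. The cheat is the assumed 2 J: with Saturday's charge counted as used, the readings put 2.68 J on each missing complex there, more than 2. So keep the direct 52.4 %, and keep the ceiling.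

5. The readings of Tuesday's flask stay flat and neither waiting nor heating adds J, so expect Z in that flask to stay near 52.4 %. South-west lifts the ceiling to 90.0 %, the same as Saturday's, which promises about 17 points more Z, though Saturday's run was warmer. Choose south-west.

The forecast says 52.4 % (51.5 % to 53.3 %), 52 % after west and 52.4 % after north, and picks south-west: “The plateau is therefore set by J supply, not by time.”

The flask gives 53.0 %, 53.0 % after west and 53.0 % after north; the best option is south-west, adding 17 points.

    Z + J → X + E (k = 0.0280 /M/min, Ea = 82.0 kJ/mol)
    X → D (k = 0.00160 /min, Ea = 113 kJ/mol)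
    X + J ⇌ G, settled at all times (K = 1.10 /M, ΔH = −51.0 kJ/mol)
    L + J → X + Z (k = 0.270 /M/min, Ea = 66.0 kJ/mol)
    E + J → X + Q (k = 2.00 /M/min, Ea = 51.0 kJ/mol)
    (constants at 40 °C)

In the flask at 96.0 h, 53.0 % of Z, 2 × 0.654 % of E and 3 × 1.91 % of Q hold J equal to 60.0 % of the L charged, which is the ceiling, with free J at 0 % of its charge. Just after the start, L + J → X + Z uses J 60 times faster than Z + J → X + E, and Z ends 7 points under the ceiling. For the neighbour charged with 0.150 equiv of J, the ceiling scales to 15.0 %; the computed Z there is 14.7 %.

(Readings and results are calculated with constants of no real substance.)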